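**Plan**

1. Cuts: the O–CMe2 bond of the 2H-pyran (retro oxa-6π, then back to a C-prenyl group); the C=C of the E-methylacrylic acid arm (Wittig); the C–isopropenyl bond at the side-chain stereocentre (conjugate addition); the C–CH2 bond at the quaternary ring carbon (allylic alkylation); two aryl–prenyl bonds.
2. Forward: 2,4,6-trihydroxybenzophenone (both carbocycles bought) → double C-prenylation to the symmetric diprenyl compound → desymmetrising dearomative allylation that brings in a crotonate handle → oxidative closure of the pyran, the only ring made → isopropenyl addition, ester-to-aldehyde, Wittig, saponification.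
3. Enabling feature: in dearomatised ring A (C1 quaternary, C2–O, C3–benzoyl, C4–O, C5–prenyl, C6–OH) the prenyl CH2 on C5 is allylic and vinylogous to the free enol O6–H, whereas O4–H is held in the hydrogen-bond chelate with the benzoyl C=O. Hydride loss therefore unveils the 1-oxatriene O6=C6–C5=CH–CH=CMe2, which closes to the pyran.
4. The C5-prenyl group has two jobs: it makes the aromatic precursor symmetric (and blocks C5) for the desymmetrisation, then it becomes the pyran.
5. Stereochemistry: C1 by ligand-controlled choice between two enantiotopic faces of a prenylated carbon (Pd allylation); the side-chain centre by ligand-controlled Rh 1,4-addition; the E-alkene from a stabilised ylide.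

Key step: step 4

Remark: ring A locants are as in line 3; the trione enols are drawn as one tautomer throughout and CIP descriptors refer to the tautomer drawn (the descriptor at C1 changes between 7/8, 9 and 11–15 without any change in space).
Assumption: the hand of the chiral ligand in step 5 is the one predicted by the usual model for this catalyst; if the sense found is the opposite, the antipodal ligand is used and nothing else changes. The hand of the ligand in step 3 is the one that gives the configuration drawn.

**Route**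

Step 1
Reactants: 1 2,4,6-trihydroxybenzophenone; 2 prenyl bromide
Product: 3 clusiaphenone B [3,5-diprenyl-2,4,6-trihydroxybenzophenone]
Conditions: 2 (2.1 equiv), 10 % aq. KOH, 0 °C
Reagents that add atoms: prenyl bromide (2), CC(C)=CCBr
Why: Phenoxide C-alkylation of the phloroglucinol anion in water, where hydrogen bonding to the phenoxide oxygens steers the allylic bromide to the two equivalent free ring carbons, should give the symmetric 3,5-diprenyl compound.

Step 2
Reactants: 4 methyl (E)-4-bromobut-2-enoate; 5 potassium acetate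
Product: 6 methyl (E)-4-acetoxybut-2-enoate
Conditions: KOAc (1.5 equiv), DMF, rt
Reagents that add atoms: potassium acetate (5), CC(=O)[O-].[K+]
Why: SN2 displacement of the primary allylic bromide by acetate should give an allylic acetate that is ionised by palladium but does not alkylate a phenol on its own, with the E-alkene untouched.

Step 3
Reactants: 3 clusiaphenone B; 6 methyl (E)-4-acetoxybut-2-enoate
Product: 7 dearomatised enoate [methyl (2E)-4-[(1S)-3-benzoyl-2,6-dihydroxy-1,5-bis(3-methylbut-2-en-1-yl)-4-oxocyclohexa-2,5-dien-1-yl]but-2-enoate]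
Conditions: Pd2(dba)3·CHCl3 (2.5 mol %), trans-N,N'-(cyclohexane-1,2-diyl)bis[2-(diphenylphosphino)benzamide] (7.5 mol %, the enantiomer that furnishes (1S)-7), 6 (1.05 equiv), THF, 0 °C → rt; pH 4 buffer
Reagents that add atoms: methyl (E)-4-acetoxybut-2-enoate (6), COC(=O)/C=C/COC(C)=O
Why: Tsuji–Trost asymmetric allylic alkylation run as a dearomatisation: zerovalent palladium ionises 6 to the 1-(methoxycarbonyl)allyl complex, which is attacked at its CH2 terminus by one of the two enantiotopic faces of a prenyl-bearing carbon of the phloroglucinolate inside the chiral ligand pocket, so that C1 is set by the ligand, while O-allylation is reversible and no external base is added, so as to hold back Michael addition of C5 to the new enoate.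

Step 4
Reactants: 7 dearomatised enoate
Product: 9 chromenone enoate [methyl (2E)-4-[(8R)-6-benzoyl-7-hydroxy-2,2-dimethyl-8-(3-methylbut-2-en-1-yl)-5-oxo-5,8-dihydro-2H-chromen-8-yl]but-2-enoate], via oxatriene 8 (not isolated)
Conditions: DDQ (1.2 equiv), PhMe, rt → 50 °C
Reagents that add atoms: none
Why: DDQ abstracts hydride from the CH2 of the C5-prenyl group, the only position that is both allylic and vinylogous to an enol (C5=C6–OH), and loss of the O6 proton gives the 1-oxatriene 8 (O6=C6–C5=CH–CH=CMe2). Oxatriene 8 closes by thermal disrotatory oxa-6π electrocyclisation, which forms the O6–CMe2 bond and the six-membered 2H-pyran. The closest known reaction type is the DDQ dehydrogenative cyclisation of ortho-prenyl phenols, 3-prenyl-4-hydroxycoumarins and lapachol to 2,2-dimethyl-2H-chromenes. No stereocentre is made (the new sp3 carbon carries two methyl groups) and the quaternary centre C1 is not touched. The step needs O6 and not O4 to close the ring: in 7 the C2 oxygen is a ketone and cannot donate, so O4–H is locked in the six-membered hydrogen-bond chelate with the benzoyl C=O, while O6–H is the free, acidic vinylogous-acid hydroxyl that becomes the carbonyl of 8. It also needs the C5-prenyl and not the C1-prenyl to react, which follows because the C1-prenyl CH2 sits on an sp3 carbon with no enol to stabilise a cation, and the enoate is electron-poor.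

Step 5
Reactants: 9 chromenone enoate; 10 isopropenylboronic acid pinacol ester
Product: 11 methyl ester [methyl (3S)-3-{[(8S)-6-benzoyl-7-hydroxy-2,2-dimethyl-8-(3-methylbut-2-en-1-yl)-5-oxo-5,8-dihydro-2H-chromen-8-yl]methyl}-4-methylpent-4-enoate]
Conditions: [RhCl(C2H4)2]2 (2.5 mol %), (R)-BINAP (6 mol %), 10 (3 equiv), KOH (1.3 equiv), dioxane/H2O 10:1, 60 °C; then 1 M HCl to pH 3
Reagents that add atoms: isopropenylboronic acid pinacol ester (10), C=C(C)B1OC(C)(C)C(C)(C)O1
Why: Hayashi–Miyaura rhodium-catalysed asymmetric 1,4-addition: the isopropenyl–rhodium species formed by transmetalation inserts the E-enoate on the α-re face left open by (R)-BINAP, which sets the side-chain centre by ligand control (S in 11, the same arrangement in space as R in the target), and the enol is carried as its potassium salt, in which C3 is too stabilised to add to the enoate.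

Step 6
Reactants: 11 methyl ester
Product: 12 aldehyde [(3S)-3-{[(8S)-6-benzoyl-7-hydroxy-2,2-dimethyl-8-(3-methylbut-2-en-1-yl)-5-oxo-5,8-dihydro-2H-chromen-8-yl]methyl}-4-methylpent-4-enal]
Conditions: i-Bu2AlH (2.3 equiv), CH2Cl2, −78 °C; MeOH, then aq. potassium sodium tartrate
Reagents that add atoms: none
Why: Partial ester reduction at −78 °C, where the tetrahedral aluminium hemiacetal collapses to the aldehyde only on work-up; the first equivalent deprotonates the enolised β-triketone, whose aluminium chelate should shield the ring and benzoyl carbonyls from hydride.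

Step 7
Reactants: 12 aldehyde; 13 ethyl 2-(triphenylphosphoranylidene)propanoate
Product: 14 ethyl ester [ethyl (2E,5R)-5-{[(8S)-6-benzoyl-7-hydroxy-2,2-dimethyl-8-(3-methylbut-2-en-1-yl)-5-oxo-5,8-dihydro-2H-chromen-8-yl]methyl}-2,6-dimethylhepta-2,6-dienoate]
Conditions: 13 (2.5 equiv), CH2Cl2, rt → 40 °C
Reagents that add atoms: ethyl 2-(triphenylphosphoranylidene)propanoate (13), CCOC(=O)C(C)=P(c1ccccc1)(c1ccccc1)c1ccccc1
Why: Wittig olefination with a stabilised ylide should give the trisubstituted E-enoate, the excess ylide covering the equivalent that the acidic enol takes up as a base.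

Step 8
Reactants: 14 ethyl ester
Product: 15 target acid [(2E,5R)-5-{[(8S)-6-benzoyl-7-hydroxy-2,2-dimethyl-8-(3-methylbut-2-en-1-yl)-5-oxo-5,8-dihydro-2H-chromen-8-yl]methyl}-2,6-dimethylhepta-2,6-dienoic acid]
Conditions: LiOH·H2O (6 equiv), THF/MeOH/H2O 3:1:1, rt → 40 °C; then 1 M HCl to pH 3 at 0 °C
Reagents that add atoms: lithium hydroxide, [Li+].[OH-]
Why: Saponification of the ethyl ester, during which the β-triketone sits as its delocalised lithium enolate and is thereby protected against retro-Claisen cleavage and against attack at the vinylogous ester carbon of the pyran; cold, brief acidification should return acid and enol without cyclisation of the alkenes.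

**Compound list**

1 | 2,4,6-trihydroxybenzophenone | O=C(c1ccccc1)c1c(O)cc(O)cc1O | starting material
2 | prenyl bromide (1-bromo-3-methylbut-2-ene) | CC(C)=CCBr | starting material
3 | clusiaphenone B, [2,4,6-trihydroxy-3,5-bis(3-methylbut-2-en-1-yl)phenyl](phenyl)methanone (achiral, symmetric) | O=C(c1ccccc1)c1c(O)c(CC=C(C)C)c(O)c(CC=C(C)C)c1O | intermediate
4 | methyl (E)-4-bromobut-2-enoate | COC(=O)/C=C/CBr | starting material
5 | potassium acetate | CC(=O)[O-].[K+] | starting material
6 | methyl (E)-4-acetoxybut-2-enoate | COC(=O)/C=C/COC(C)=O | intermediate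
7 | methyl (2E)-4-[(1S)-3-benzoyl-2,6-dihydroxy-1,5-bis(3-methylbut-2-en-1-yl)-4-oxocyclohexa-2,5-dien-1-yl]but-2-enoate | COC(=O)/C=C/C[C@@]1(CC=C(C)C)C(O)=C(C(=O)c2ccccc2)C(=O)C(CC=C(C)C)=C1O | intermediate
8 | oxatriene, methyl (2E)-4-[(1S)-3-benzoyl-4-hydroxy-1-(3-methylbut-2-en-1-yl)-5-(3-methylbut-2-en-1-ylidene)-2,6-dioxocyclohex-3-en-1-yl]but-2-enoate, dimethylvinyl group cis to C6 | COC(=O)/C=C/C[C@@]1(CC=C(C)C)C(=O)C(C(=O)c2ccccc2)=C(O)/C(=C/C=C(C)C)C1=O | intermediate (not isolated)
9 | methyl (2E)-4-[(8R)-6-benzoyl-7-hydroxy-2,2-dimethyl-8-(3-methylbut-2-en-1-yl)-5-oxo-5,8-dihydro-2H-chromen-8-yl]but-2-enoate | COC(=O)/C=C/C[C@@]1(CC=C(C)C)C(O)=C(C(=O)c2ccccc2)C(=O)C2=C1OC(C)(C)C=C2 | intermediate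
10 | isopropenylboronic acid pinacol ester (2-isopropenyl-4,4,5,5-tetramethyl-1,3,2-dioxaborolane) | C=C(C)B1OC(C)(C)C(C)(C)O1 | starting material
11 | methyl (3S)-3-{[(8S)-6-benzoyl-7-hydroxy-2,2-dimethyl-8-(3-methylbut-2-en-1-yl)-5-oxo-5,8-dihydro-2H-chromen-8-yl]methyl}-4-methylpent-4-enoate | C=C(C)[C@H](CC(=O)OC)C[C@@]1(CC=C(C)C)C(O)=C(C(=O)c2ccccc2)C(=O)C2=C1OC(C)(C)C=C2 | intermediate
12 | (3S)-3-{[(8S)-6-benzoyl-7-hydroxy-2,2-dimethyl-8-(3-methylbut-2-en-1-yl)-5-oxo-5,8-dihydro-2H-chromen-8-yl]methyl}-4-methylpent-4-enal | C=C(C)[C@H](CC=O)C[C@@]1(CC=C(C)C)C(O)=C(C(=O)c2ccccc2)C(=O)C2=C1OC(C)(C)C=C2 | intermediate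
13 | ethyl 2-(triphenylphosphoranylidene)propanoate | CCOC(=O)C(C)=P(c1ccccc1)(c1ccccc1)c1ccccc1 | starting material
14 | ethyl (2E,5R)-5-{[(8S)-6-benzoyl-7-hydroxy-2,2-dimethyl-8-(3-methylbut-2-en-1-yl)-5-oxo-5,8-dihydro-2H-chromen-8-yl]methyl}-2,6-dimethylhepta-2,6-dienoate | C=C(C)[C@H](C/C=C(\C)C(=O)OCC)C[C@@]1(CC=C(C)C)C(O)=C(C(=O)c2ccccc2)C(=O)C2=C1OC(C)(C)C=C2 | intermediate
15 | (2E,5R)-5-{[(8S)-6-benzoyl-7-hydroxy-2,2-dimethyl-8-(3-methylbut-2-en-1-yl)-5-oxo-5,8-dihydro-2H-chromen-8-yl]methyl}-2,6-dimethylhepta-2,6-dienoic acid | C=C(C)[C@H](C/C=C(\C)C(=O)O)C[C@@]1(CC=C(C)C)C(O)=C(C(=O)c2ccccc2)C(=O)C2=C1OC(C)(C)C=C2 | target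

**Count**

Total steps: 8. Longest linear sequence: 7 (steps 1, 3, 4, 5, 6, 7, 8).

**Three steps most likely to fail**

Step 5. What may go wrong: slow transfer of the 1-substituted alkenyl group to a β-alkyl enoate on a substrate whose triketonate can chelate rhodium, with erosion of facial control. Fallback by auxiliary control, setting out from 9: saponification (LiOH, THF/H2O) should give the enoic acid F1. Activation as the pivalic mixed anhydride (t-BuCOCl, Et3N) and acylation of lithiated (R)-4-phenyloxazolidin-2-one should give the N-enoyl imide F2. Copper-mediated conjugate addition of isopropenylmagnesium bromide (CuBr·SMe2, THF, −40 °C, excess reagent to cover the acidic enol) should occur anti to the phenyl group of the chelated s-cis imide and give the adduct F3. Methanolysis (NaOMe, MeOH, 0 °C) releases the auxiliary and comes back to the route at 11.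

Step 3. What may go wrong: insufficient discrimination between the two enantiotopic faces, because the ester-bearing allyl unit differs from the parent allyl systems on which this ligand class is known to perform, together with some double allylation. Fallback by resolution, setting out from 3 and 6: the same allylation with achiral Pd(PPh3)4 should give racemic 7, which is separated by preparative chromatography on a chiral stationary phase (amylose tris(3,5-dimethylphenylcarbamate)). The unwanted enantiomer F4 is set aside and the route is rejoined at 7. The later ligand-controlled step 5 turns any remaining minor enantiomer into a separable diastereomer.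

Step 4. What may go wrong: loss of regiocontrol in the electrocyclisation (closure through O4 after tautomer exchange) or over-oxidation of the electron-rich enol. Fallback that fixes the ring oxygen before the ring is made, setting out from 1: para-selective O-alkylation with 3-chloro-3-methylbut-1-yne (K2CO3, KI, catalytic copper iodide CuI, acetone) should give the aryl 1,1-dimethylpropargyl ether F5. 6-endo hydroarylation catalysed by Ph3PAuNTf2 (CH2Cl2, rt) keeps that O–C bond and should give the chromene F6. C-prenylation at the only free ring carbon (2, aq. KOH, 0 °C) should give the 8-prenylchromene F7. Dearomative allylation of F7 with 6 under the conditions of step 3 (with the enantiomer of the ligand that gives the 8R product), a face-selective attack at the single nucleophilic carbon, comes back to the route at 9.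

**Further compounds**

F1 | step 5 | (2E)-4-[(8R)-6-benzoyl-7-hydroxy-2,2-dimethyl-8-(3-methylbut-2-en-1-yl)-5-oxo-5,8-dihydro-2H-chromen-8-yl]but-2-enoic acid | OC(=O)/C=C/C[C@@]1(CC=C(C)C)C(O)=C(C(=O)c2ccccc2)C(=O)C2=C1OC(C)(C)C=C2
F2 | step 5 | (4R)-3-{(2E)-4-[(8R)-6-benzoyl-7-hydroxy-2,2-dimethyl-8-(3-methylbut-2-en-1-yl)-5-oxo-5,8-dihydro-2H-chromen-8-yl]but-2-enoyl}-4-phenyloxazolidin-2-one | O=C(/C=C/C[C@@]1(CC=C(C)C)C(O)=C(C(=O)c2ccccc2)C(=O)C2=C1OC(C)(C)C=C2)N1C(=O)OC[C@H]1c1ccccc1
F3 | step 5 | (4R)-3-[(3S)-3-{[(8S)-6-benzoyl-7-hydroxy-2,2-dimethyl-8-(3-methylbut-2-en-1-yl)-5-oxo-5,8-dihydro-2H-chromen-8-yl]methyl}-4-methylpent-4-enoyl]-4-phenyloxazolidin-2-one | C=C(C)[C@H](CC(=O)N1C(=O)OC[C@H]1c1ccccc1)C[C@@]1(CC=C(C)C)C(O)=C(C(=O)c2ccccc2)C(=O)C2=C1OC(C)(C)C=C2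
F4 | step 3 | methyl (2E)-4-[(1R)-3-benzoyl-2,6-dihydroxy-1,5-bis(3-methylbut-2-en-1-yl)-4-oxocyclohexa-2,5-dien-1-yl]but-2-enoate (enantiomer of 7) | COC(=O)/C=C/C[C@]1(CC=C(C)C)C(O)=C(C(=O)c2ccccc2)C(=O)C(CC=C(C)C)=C1O
F5 | step 4 | [2,6-dihydroxy-4-(2-methylbut-3-yn-2-yloxy)phenyl](phenyl)methanone | C#CC(C)(C)Oc1cc(O)c(C(=O)c2ccccc2)c(O)c1
F6 | step 4 | (5,7-dihydroxy-2,2-dimethyl-2H-chromen-6-yl)(phenyl)methanone | CC1(C)C=Cc2c(O)c(C(=O)c3ccccc3)c(O)cc2O1
F7 | step 4 | [5,7-dihydroxy-2,2-dimethyl-8-(3-methylbut-2-en-1-yl)-2H-chromen-6-yl](phenyl)methanone | CC1(C)C=Cc2c(O)c(C(=O)c3ccccc3)c(O)c(CC=C(C)C)c2O1
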